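**Route outline**

1. Retrosynthesis: after the MOM ether, ring B (the benzene ring of the chroman) is cut in one stroke at C6–C7, C7–C8 and C4a–C5, with C5–C6 kept as a triple bond. This gives a chromone-bearing methoxyalkyne and a 2-methyl-dihydropyran-3-carbonyl chloride as vinylketene precursor. The alkyne is cut at its bond to chromone C3 (Stille), the chromone at C2 (enaminone), the dihydropyran at O–CMe2 and at the prenyl C–C bond.
2. Enabling feature: ring B is a pentasubstituted benzene whose three oxygens are all different and sit on alternate carbons (chroman locants: free OH on C7, OMe on C5, ring ether O1 on C8a). They are interleaved with the chromone on C6, the CH2 on C4a and H on C8. Atom for atom this is a ketene C=O (C7), a methoxyalkyne carrying the chromone (C5, C6) and the C=C–CH3 enol ether unit of a 2-methyldihydropyran (C4a, C8a, C8).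
3. Forward: the dihydropyran ring is closed first (prenylated acetoacetate, acid cycloisomerization) and converted to the acid chloride. The chromone bicycle is made separately by iodocyclization of an enaminone and receives the methoxyethynyl group by Stille coupling.
4. The benzannulation builds ring B last. This fuses the new benzene to the dihydropyran (giving the chroman) and forms the aryl–chromone bond; acid then removes the MOM group.
5. Stereochemistry: the target has no stereocentre. The centres of the alkylated keto ester and of the transient spirocyclobutenone are racemic and disappear.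

Key step: step 10

**Steps**

Step 1
Reactants: 1 ethyl acetoacetate; 2 prenyl bromide (1-bromo-3-methylbut-2-ene)
Product: 3 ethyl 2-acetyl-5-methylhex-4-enoate (racemic)
Conditions: NaH (1.0 equiv), THF, 0 °C; then 2 (0.9 equiv), 0 °C to rt
Reagents that add atoms: none
Why: Acetoacetic ester alkylation: the sodium enolate of 1 is C-alkylated by the primary allylic bromide (SN2), a slight excess of 1 limiting dialkylation; the new stereocentre is racemic and is erased in step 2.

Step 2
Reactants: 3 ethyl 2-acetyl-5-methylhex-4-enoate
Product: 4 ethyl 2,6,6-trimethyl-5,6-dihydro-4H-pyran-3-carboxylate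
Conditions: TfOH (5 mol %), CH2Cl2, 0 °C to rt; Et3N quench
Reagents that add atoms: none
Why: Acid-catalysed cycloisomerization of a 2-prenyl-1,3-dicarbonyl compound: Markovnikov protonation of the trisubstituted alkene gives a tertiary cation that the enol oxygen of the ketone captures in a six-membered ring closure, the conjugated β-alkoxy acrylate being the thermodynamic product.

Step 3
Reactants: 4 ethyl 2,6,6-trimethyl-5,6-dihydro-4H-pyran-3-carboxylate
Product: 5 potassium 2,6,6-trimethyl-5,6-dihydro-4H-pyran-3-carboxylate
Conditions: KOH (1.05 equiv), EtOH/H2O, reflux; evaporation, azeotropic drying with toluene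
Reagents that add atoms: potassium hydroxide, [K+].[OH-]
Why: Saponification of the vinylogous carbonate ester; the acid is kept as its dry potassium salt so that the acid-labile enol ether never meets aqueous acid.

Step 4
Reactants: 5 potassium 2,6,6-trimethyl-5,6-dihydro-4H-pyran-3-carboxylate
Product: 6 2,6,6-trimethyl-5,6-dihydro-4H-pyran-3-carbonyl chloride
Conditions: (COCl)2 (1.05 equiv), toluene, 0 °C to rt; filtered under argon and used as a crude toluene solution
Reagents that add atoms: oxalyl chloride, O=C(Cl)C(=O)Cl
Why: Acid chloride formation from a carboxylate salt and oxalyl chloride passes through the mixed anhydride and releases only CO, CO2 and KCl, so no free HCl can add to the enol ether or ionize the tertiary ether; 2-methyl-dihydropyran-3-carbonyl chlorides are a known, usable class.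

Step 5
Reactants: 7 2,4-dihydroxyacetophenone
Product: 8 1-[2-hydroxy-4-(methoxymethoxy)phenyl]ethanone
Conditions: MOMCl (1.1 equiv), iPr2NEt, CH2Cl2, 0 °C to rt
Reagents that add atoms: chloromethyl methyl ether, COCCl
Why: O-alkylation with MOMCl is selective for the 4-OH because the 2-OH is held in a hydrogen bond to the acetyl carbonyl and is far less nucleophilic.

Step 6
Reactants: 8 1-[2-hydroxy-4-(methoxymethoxy)phenyl]ethanone; 9 N,N-dimethylformamide dimethyl acetal
Product: 10 (E)-3-(dimethylamino)-1-[2-hydroxy-4-(methoxymethoxy)phenyl]prop-2-en-1-one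
Conditions: 9 (2 equiv), toluene, 95 °C
Reagents that add atoms: none
Why: Condensation of the methyl ketone with the amide acetal gives the vinylogous amide as its E isomer under thermodynamic control, and supplies the carbon that becomes chromone C2.

Step 7
Reactants: 10 (E)-3-(dimethylamino)-1-[2-hydroxy-4-(methoxymethoxy)phenyl]prop-2-en-1-one
Product: 11 3-iodo-7-(methoxymethoxy)chromen-4-one
Conditions: I2 (1.5 equiv), pyridine (1.5 equiv), CHCl3, rt; aq Na2S2O3
Reagents that add atoms: iodine, II
Why: Iodine-induced cyclization of an ortho-hydroxyaryl enaminone: iodination at the α-carbon, attack of the phenol on the iminium carbon and loss of dimethylamine give the 3-iodochromone, pyridine keeping the medium non-acidic for the MOM ether.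

Step 8
Reactants: 12 chloroacetaldehyde dimethyl acetal
Product: 14 tributyl(methoxyethynyl)stannane, via lithium methoxyacetylide 13 (not isolated)
Conditions: LiNEt2 (3.1 equiv, from Et2NH and n-BuLi), THF, −78 to 0 °C; then Bu3SnCl (1.0 equiv), −78 °C to rt; non-aqueous work-up, short-path distillation
Reagents that add atoms: tributyltin chloride, CCCC[Sn](Cl)(CCCC)CCCC
Why: Known one-flask route to metallated alkoxyacetylenes: two successive amide-induced eliminations (MeOH, then HCl) give methoxyacetylene, the third equivalent of amide deprotonates it, and the acetylide is stannylated at carbon.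

Step 9
Reactants: 11 3-iodo-7-(methoxymethoxy)chromen-4-one; 14 tributyl(methoxyethynyl)stannane
Product: 15 3-(methoxyethynyl)-7-(methoxymethoxy)chromen-4-one
Conditions: Pd(PPh3)4 (5 mol %), CuI (10 mol %), DMF, rt to 40 °C, dark; aq KF, then Et3N-deactivated silica
Reagents that add atoms: none
Why: Stille coupling of an α-iodo-enone-type vinyl iodide (fast oxidative addition to zerovalent palladium) with an alkynylstannane, the alkynyl group transferring selectively from tin and CuI (monovalent copper) speeding transmetalation, so that the acid-sensitive ynol ether forms near room temperature and is isolated without contact with acid.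

Step 10
Reactants: 6 2,6,6-trimethyl-5,6-dihydro-4H-pyran-3-carbonyl chloride; 15 3-(methoxyethynyl)-7-(methoxymethoxy)chromen-4-one
Product: 20 7-O-methoxymethyl glycyrrhizaisoflavone C, via vinylketene 16 (not isolated), via spirocyclobutenone 17 (not isolated), via dienylketene 18 (not isolated), via cyclohexadienone 19 (not isolated)
Conditions: 15 (1.0 equiv), Et3N (3 equiv), toluene, rt; 6 (1.8 equiv) in toluene added over 4 h; then 80 °C; then K2CO3, MeOH, rt (cleaves any phenol ester formed by over-acylation)
Reagents that add atoms: none
Why: Proposed new method: Et3N removes HCl from 6 across the acyl carbon and the 2-methyl group (1,4-elimination; these are the only hydrogens whose loss can give a ketene) to form vinylketene 16, whose central carbon is attacked by the nucleophilic, chromone-bearing carbon of ynol ether 15, and a [2+2] cycloaddition closes the four-membered ring of 17; on warming, 17 opens reversibly (conrotatory, four electrons) to dienylketene 18, the isomer with the exocyclic methylene cis to the ketene closes by a disrotatory six-electron electrocyclization to 19, and 19 enolizes to phenol 20. The closest known reaction types are the Danheiser benzannulation of vinylketenes with alkoxyalkynes and the naphthol synthesis from arylacetyl chlorides, a tertiary amine and alkoxyalkynes; vinylketene formation from a β-alkoxy enoyl chloride and an ynol ether carrying a chromone are the untested elements. Ring closures: the cyclobutenone by [2+2] cycloaddition (transient) and ring B by 6π-electrocyclization, which fuses the new benzene onto the dihydropyran and thereby completes the chroman. No stereocentre is set: the spiro carbon of 17 is racemic and ends as aromatic C4a. The step needs the regiochemistry that joins the ketene carbonyl carbon to the chromone-bearing alkyne carbon (so that C7 carries OH, C6 the chromone and C5 the OMe), which the polarization of the triple bond by OMe imposes, and it needs the ketene to prefer the ynol ether over the chromone C2=C3 bond, over dimerization and over phenol acylation, which the high ketenophilicity of the ynol ether, the slow addition of 6 and the MOM cap on the chromone 7-OH provide. Because the three oxygens of ring B come from three different sources (ketene oxygen as free OH, alkyne OMe, pyran oxygen), no phenol ever has to be distinguished from another.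

Step 11
Reactants: 20 7-O-methoxymethyl glycyrrhizaisoflavone C
Product: 21 glycyrrhizaisoflavone C
Conditions: HCl (1 M in MeOH), MeOH/THF, 45 °C
Reagents that add atoms: none
Why: Acid-catalysed methanolysis of the MOM acetal; the aryl methyl ether, the tertiary-alkyl aryl ether of the chroman and the chromone are stable to dilute methanolic HCl.

**Compound list**

1 | ethyl acetoacetate | CCOC(=O)CC(C)=O | starting material
2 | prenyl bromide (1-bromo-3-methylbut-2-ene) | CC(C)=CCBr | starting material
3 | ethyl 2-acetyl-5-methylhex-4-enoate (racemic) | CCOC(=O)C(CC=C(C)C)C(C)=O | intermediate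
4 | ethyl 2,6,6-trimethyl-5,6-dihydro-4H-pyran-3-carboxylate | CCOC(=O)C1=C(C)OC(C)(C)CC1 | intermediate
5 | potassium 2,6,6-trimethyl-5,6-dihydro-4H-pyran-3-carboxylate | CC1=C(C(=O)[O-])CCC(C)(C)O1.[K+] | intermediate
6 | 2,6,6-trimethyl-5,6-dihydro-4H-pyran-3-carbonyl chloride | O=C(Cl)C1=C(C)OC(C)(C)CC1 | intermediate
7 | 2,4-dihydroxyacetophenone | CC(=O)c1ccc(O)cc1O | starting material
8 | 1-[2-hydroxy-4-(methoxymethoxy)phenyl]ethanone | CC(=O)c1ccc(OCOC)cc1O | intermediate
9 | N,N-dimethylformamide dimethyl acetal | COC(OC)N(C)C | starting material
10 | (E)-3-(dimethylamino)-1-[2-hydroxy-4-(methoxymethoxy)phenyl]prop-2-en-1-one | CN(C)/C=C/C(=O)c1ccc(OCOC)cc1O | intermediate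
11 | 3-iodo-7-(methoxymethoxy)chromen-4-one | COCOc1ccc2c(c1)occ(I)c2=O | intermediate
12 | chloroacetaldehyde dimethyl acetal | COC(CCl)OC | starting material
13 | lithium methoxyacetylide (not isolated) | COC#C[Li] | intermediate
14 | tributyl(methoxyethynyl)stannane | CCCC[Sn](CCCC)(CCCC)C#COC | intermediate
15 | 3-(methoxyethynyl)-7-(methoxymethoxy)chromen-4-one | COC#Cc1coc2cc(OCOC)ccc2c1=O | intermediate
16 | vinylketene, (6,6-dimethyl-2-methylideneoxan-3-ylidene)methanone (not isolated) | O=C=C1CCC(C)(C)OC1=C | intermediate
17 | spirocyclobutenone, 3-methoxy-2-[7-(methoxymethoxy)-4-oxochromen-3-yl]-7,7-dimethyl-5-methylidene-6-oxaspiro[3.5]non-2-en-1-one (racemic, not isolated) | COC1=C(c2coc3cc(OCOC)ccc3c2=O)C(=O)C14CCC(C)(C)OC4=C | intermediate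
18 | dienylketene, 3-[(3E)-6,6-dimethyl-2-methylideneoxan-3-ylidene]-3-methoxy-2-[7-(methoxymethoxy)-4-oxochromen-3-yl]prop-1-en-1-one (not isolated) | O=C=C(c1coc2cc(OCOC)ccc2c1=O)/C(OC)=C3/CCC(C)(C)OC3=C | intermediate
19 | cyclohexadienone, 5-methoxy-6-[7-(methoxymethoxy)-4-oxochromen-3-yl]-2,2-dimethyl-3,4-dihydro-2H-chromen-7(8H)-one (not isolated) | O=C1CC2=C(CCC(C)(C)O2)C(OC)=C1c1coc2cc(OCOC)ccc2c1=O | intermediate
20 | 7-O-methoxymethyl glycyrrhizaisoflavone C, 3-(7-hydroxy-5-methoxy-2,2-dimethylchroman-6-yl)-7-(methoxymethoxy)chromen-4-one | COCOc1ccc2c(c1)occ(-c1c(O)cc3c(c1OC)CCC(C)(C)O3)c2=O | intermediate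
21 | glycyrrhizaisoflavone C, 7-hydroxy-3-(7-hydroxy-5-methoxy-2,2-dimethylchroman-6-yl)chromen-4-one | COc1c2c(cc(O)c1-c1coc3cc(O)ccc3c1=O)OC(C)(C)CC2 | target

**Step count**

Total: 11 steps. Longest linear sequence: 6 steps (steps 1, 2, 3, 4, 10, 11, or equally steps 5, 6, 7, 9, 10, 11).

**Steps most likely to fail**

1. Step 10 (proposed new method). The 1,4-dehydrochlorination may be slower than other reactions of the acylammonium species. The vinylketene may dimerize or oligomerize before it meets the hindered aryl ynol ether. The ring-opened ketene may also be intercepted before it electrocyclizes. The fallback uses known chemistry only: it gives up the benzannulation and makes the isoflavone by oxidative aryl migration in a chalcone. It sets out from 8 and comes back at 21. Phloroglucinol and 3-methylbut-2-enoic acid are condensed in MeSO3H/P2O5 to 5,7-dihydroxy-2,2-dimethylchroman-4-one F1. Only the non-chelated 7-OH is alkylated (MOMCl, iPr2NEt), giving 5-hydroxy-7-(methoxymethoxy)-2,2-dimethylchroman-4-one F2. ClCO2Et/Et3N converts the chelated phenol into ethyl 7-(methoxymethoxy)-2,2-dimethyl-4-oxochroman-5-yl carbonate F3. NaBH4 in aqueous THF then reduces the ortho-acyl carbonate through a quinone methide to 7-(methoxymethoxy)-2,2-dimethylchroman-5-ol F4. Magnesium-mediated ortho-formylation (MgCl2, Et3N, paraformaldehyde, MeCN, reflux) can only reach C6, the single free ortho position of the 5-OH, and gives 5-hydroxy-7-(methoxymethoxy)-2,2-dimethylchroman-6-carbaldehyde F5. MeI/K2CO3 gives 5-methoxy-7-(methoxymethoxy)-2,2-dimethylchroman-6-carbaldehyde F6. Claisen–Schmidt condensation of F6 with 8 (KOH, EtOH) gives the chalcone (E)-1-[2-hydroxy-4-(methoxymethoxy)phenyl]-3-[5-methoxy-7-(methoxymethoxy)-2,2-dimethylchroman-6-yl]prop-2-en-1-one F7. Tl(NO3)3·3H2O in MeOH/HC(OMe)3 induces the 1,2-shift of the electron-rich aryl group to 1-[2-hydroxy-4-(methoxymethoxy)phenyl]-3,3-dimethoxy-2-[5-methoxy-7-(methoxymethoxy)-2,2-dimethylchroman-6-yl]propan-1-one F8. HCl in MeOH closes the chromone ring and removes both MOM groups to give 21. In this fallback the three oxygens are told apart by the chelation of the 5-OH to the C4 ketone and not by the annulation, at the cost of a longer sequence.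

2. Step 9. Transmetalation from tin may be too slow at the temperature the ynol ether tolerates, so that hydration or oligomerization of the alkoxyalkyne and homocoupling outrun the cross-coupling; the product may also be lost on acidic supports. The fallback changes the organometallic partner and removes the isolated tin reagent (Negishi coupling). It sets out from 12 and comes back at 15, bypassing 14. Lithium acetylide 13, generated as in step 8, is transmetalated with ZnCl2 at −78 °C to chloro(methoxyethynyl)zinc F9. F9 is coupled in the same flask with 11 (Pd(PPh3)4, THF, 0 °C to rt), and the crude 15 is filtered through basic alumina and taken directly into step 10.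

3. Step 4. Traces of HCl may add to the enol ether or ionize the tertiary C–O bond, and the chloride may degrade on concentration. The fallback gives up the acid chloride and generates the ketene from the carboxylate by in situ activation. It sets out from 5 and comes back at 16, and so at 20. In toluene/MeCN containing 15 and Et3N, 5 reacts with 2-chloro-1-methylpyridinium iodide to give 1-methyl-2-[(2,6,6-trimethyl-5,6-dihydro-4H-pyran-3-carbonyl)oxy]pyridinium iodide F10. Et3N converts F10 by the same 1,4-elimination into 16, which continues as in step 10.

**Further compounds**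

F1 | step 10 | 5,7-dihydroxy-2,2-dimethylchroman-4-one | CC1(C)CC(=O)c2c(O)cc(O)cc2O1
F2 | step 10 | 5-hydroxy-7-(methoxymethoxy)-2,2-dimethylchroman-4-one | CC1(C)CC(=O)c2c(O)cc(OCOC)cc2O1
F3 | step 10 | ethyl 7-(methoxymethoxy)-2,2-dimethyl-4-oxochroman-5-yl carbonate | CCOC(=O)Oc1cc(OCOC)cc2OC(C)(C)CC(=O)c12
F4 | step 10 | 7-(methoxymethoxy)-2,2-dimethylchroman-5-ol | CC1(C)CCc2c(O)cc(OCOC)cc2O1
F5 | step 10 | 5-hydroxy-7-(methoxymethoxy)-2,2-dimethylchroman-6-carbaldehyde | CC1(C)CCc2c(O)c(C=O)c(OCOC)cc2O1
F6 | step 10 | 5-methoxy-7-(methoxymethoxy)-2,2-dimethylchroman-6-carbaldehyde | CC1(C)CCc2c(OC)c(C=O)c(OCOC)cc2O1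
F7 | step 10 | (E)-1-[2-hydroxy-4-(methoxymethoxy)phenyl]-3-[5-methoxy-7-(methoxymethoxy)-2,2-dimethylchroman-6-yl]prop-2-en-1-one | COCOc1ccc(C(=O)/C=C/c2c(OC)c3CCC(C)(C)Oc3cc2OCOC)c(O)c1
F8 | step 10 | 1-[2-hydroxy-4-(methoxymethoxy)phenyl]-3,3-dimethoxy-2-[5-methoxy-7-(methoxymethoxy)-2,2-dimethylchroman-6-yl]propan-1-one (racemic) | COCOc1ccc(C(=O)C(C(OC)OC)c2c(OC)c3CCC(C)(C)Oc3cc2OCOC)c(O)c1
F9 | step 9 | chloro(methoxyethynyl)zinc | COC#C[Zn]Cl
F10 | step 4 | 1-methyl-2-[(2,6,6-trimethyl-5,6-dihydro-4H-pyran-3-carbonyl)oxy]pyridinium iodide | C[n+]1ccccc1OC(=O)C1=C(C)OC(C)(C)CC1.[I-]
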